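**Retrosynthetic overview**

1. Numbering: C1 (alkyne CH) to C15 (ethyl CH3) along the chain. O1 bridges C7 and C13 in the eight-membered oxocene ring.
2. Late disconnections: the Z-enyne at C3=C4 (Peterson olefination of a C4 α-chloro aldehyde), C5–C6 (syn-selective γ-chloroallylboration of a C6 aldehyde), and C12–Br (SN2 inversion of a 12R alcohol).
3. Core disconnection: C11–C12 is excised as a two-carbon unit. Joining C10 to C13 instead contracts the oxocene to a 5-chloro-6-ethyl-2,3-dihydro-4H-pyran-4-one. The forward key step is therefore a [2+2] photocycloaddition (C10–C11 and C12–C13 together), followed by cleavage of the auxiliary C10–C13 bond.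
4. Enabling feature: in the oxocene ring the ether carbon C13 (donor O1) and the chloroalkene carbon C10 (flanked by C9) stand 1,4 across C11–C12. This maps onto a push–pull O1–C13=C10–C9=O enone chromophore and later onto a donor–acceptor cyclobutane. C6–O lies 1,3 to C13 across O1, so an O–Si(iPr)2–O tether can carry the vinyloxy two-carbon unit to one face.
5. Ring order: six-membered pyranone (step 4), cyclobutane plus temporary eight-membered dioxasilocane (step 8), fragmentation to the oxocene (step 9), removal of the tether ring (step 12).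

Key step: step 8

Remark: the catalogue (R)-enantiomer of 3-hydroxy-γ-butyrolactone is assumed as chiral pool source, and its carbinol carbon becomes C7 (R). Descriptors such as 7R, 12R refer to the target numbering given above.

**Step 1**
Reactants: 1 (R)-3-hydroxy-γ-butyrolactone
Product: 2 (3R)-3,4-dihydroxy-N-methoxy-N-methylbutanamide
Conditions: MeNH(OMe)·HCl, AlMe3, CH2Cl2, 0 °C to rt
Reagents that add atoms: N,O-dimethylhydroxylamine hydrochloride, CNOC.Cl
Why: Aluminium-amide aminolysis of a lactone (Weinreb amide formation) opens the ring without touching the chiral-pool carbinol centre that becomes C7.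

**Step 2**
Reactants: 2 (3R)-3,4-dihydroxy-N-methoxy-N-methylbutanamide
Product: 3 (3R)-4-(tert-butyldimethylsilyloxy)-3-hydroxy-N-methoxy-N-methylbutanamide
Conditions: TBSCl, imidazole, CH2Cl2, 0 °C
Reagents that add atoms: tert-butyldimethylsilyl chloride, CC(C)(C)[Si](C)(C)Cl
Why: Sterically controlled monosilylation of the primary hydroxyl of a 1,2-diol leaves the C7 hydroxyl free for the later ring closure and prevents furan formation from a free 1,4-hydroxy ketone.

**Step 3**
Reactants: 3 (3R)-4-(tert-butyldimethylsilyloxy)-3-hydroxy-N-methoxy-N-methylbutanamide; 4 1-butyne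
Product: 6 (2R)-1-(tert-butyldimethylsilyloxy)-2-hydroxyoct-5-yn-4-one, via lithium but-1-yn-1-ide 5 (not isolated)
Conditions: 4, n-BuLi, THF, −78 °C; then 3, −78 to −20 °C
Reagents that add atoms: none
Why: In this Weinreb ketone synthesis the chelated tetrahedral adduct stops at the ynone stage, and excess acetylide only deprotonates the free hydroxyl.

**Step 4**
Reactants: 6 (2R)-1-(tert-butyldimethylsilyloxy)-2-hydroxyoct-5-yn-4-one
Product: 7 (2R)-2-[(tert-butyldimethylsilyloxy)methyl]-6-ethyl-2,3-dihydro-4H-pyran-4-one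
Conditions: Ph3PAuCl, AgOTf (5 mol % each), CH2Cl2, rt, dark
Reagents that add atoms: none
Why: Carbophilic-metal-catalysed 6-endo-dig cycloisomerisation (oxa-Michael type) of a β-hydroxy ynone forms the O1–C13 bond and the six-membered vinylogous ester with C7 untouched.

**Step 5**
Reactants: 7 (2R)-2-[(tert-butyldimethylsilyloxy)methyl]-6-ethyl-2,3-dihydro-4H-pyran-4-one
Product: 8 (2R)-2-[(tert-butyldimethylsilyloxy)methyl]-5-chloro-6-ethyl-2,3-dihydro-4H-pyran-4-one
Conditions: NCS, MeCN, 0 °C to rt, dark
Reagents that add atoms: N-chlorosuccinimide, O=C1CCC(=O)N1Cl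
Why: In this electrophilic α-halogenation of a vinylogous ester the enol-ether-like C10 is the only nucleophilic carbon, and loss of its proton restores the push–pull alkene.

**Step 6**
Reactants: 8 (2R)-2-[(tert-butyldimethylsilyloxy)methyl]-5-chloro-6-ethyl-2,3-dihydro-4H-pyran-4-one
Product: 9 (2R)-5-chloro-6-ethyl-2-(hydroxymethyl)-2,3-dihydro-4H-pyran-4-one
Conditions: HF·pyridine, THF, 0 °C
Reagents that add atoms: none
Why: Fluoride desilylation under mildly acidic conditions avoids the retro-oxa-Michael opening that a basic fluoride source could trigger.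

**Step 7**
Reactants: 9 (2R)-5-chloro-6-ethyl-2-(hydroxymethyl)-2,3-dihydro-4H-pyran-4-one; 10 trimethyl(vinyloxy)silane; 11 dichlorodiisopropylsilane
Product: 14 (2R)-5-chloro-2-{[diisopropyl(vinyloxy)silyl]oxymethyl}-6-ethyl-2,3-dihydro-4H-pyran-4-one, via lithium ethenolate 12 (not isolated), via chloro(diisopropyl)(vinyloxy)silane 13 (not isolated)
Conditions: 10, MeLi, THF, 0 °C to rt; add to 11, THF, −78 °C; then 9, imidazole, −78 °C to rt
Reagents that add atoms: none
Why: In this unsymmetrical silaketal synthesis by sequential substitution at silicon, O-silylation of the acetaldehyde enolate stops after one chloride for steric reasons, and the primary alcohol takes the remaining Si–Cl bond.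

**Step 8**
Reactants: 14 (2R)-5-chloro-2-{[diisopropyl(vinyloxy)silyl]oxymethyl}-6-ethyl-2,3-dihydro-4H-pyran-4-one
Product: 15 tricyclic photoadduct (7R,10R,12R,13R)
Conditions: hν (366 nm LED, Pyrex), MeCN (3 mM), Ar, 0 °C
Reagents that add atoms: none
Why: Excitation of the chloro-dihydropyranone and intersystem crossing give the twisted triplet enone, which bonds C10 to the CH2 terminus C11 of the tethered vinyloxy group to give a 1,4-biradical with its spins on C12 (α-silyloxy) and C13 (tertiary, α-alkoxy); spin inversion and C12–C13 coupling then complete the cyclobutane, so both new C–C bonds arise in one photochemical operation. The closest known reaction types are the intramolecular enone–alkene [2+2] photocycloaddition through a temporary silicon tether and the cycloaddition half of the de Mayo reaction as run on 2,3-dihydro-4H-pyran-4-ones. Two rings close: the four-membered ring by the stepwise straight (head-to-tail) [2+2] mode, cis-fused to the pyranone, and with it the temporary eight-membered 1,3-dioxa-2-silocane ring C13–O1–C7–C6–O–Si–O–C12. C12 is set as 12R by the tether, because C6 on the 7R centre can hand the alkene only to its own face of the pyranone and the C6–O–Si–O–C12 span reaches only if the C12–O bond points endo, back over O1; C10 (R) and C13 (R) follow from cis-fusion on that face and are temporary, since step 9 erases both. The step needs head-to-tail regiochemistry (oxygen-bearing carbon to C13), which both the polarity of the donor alkene toward the triplet enone and the smaller temporary ring favour over the crossed nine-membered alternative, and it needs intramolecular capture, which high dilution secures. Irradiation at 366 nm addresses only the enone chromophore, so the α-chloro ketone product, the Si–O bonds and the C–Cl bond should not be photolysed.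

**Step 9**
Reactants: 15 tricyclic photoadduct (7R,10R,12R,13R)
Product: 17 bridged triethylsilyl enol ether (7R,12R,13R), via bridged oxocarbenium triflate 16 (not isolated)
Conditions: Et3SiH (3 equiv), Et3SiOTf (20 mol %), 2,6-di-tert-butyl-4-methylpyridine (10 mol %), CH2Cl2, −78 to −40 °C
Reagents that add atoms: triethylsilane, CC[SiH](CC)CC
Why: Proposed new method: Et3SiOTf silylates the C9 carbonyl oxygen, and the C10–C13 bond, flanked by the O1 lone pair (donor on C13) and the silyloxycarbenium ion (acceptor on C10) and weakened by cyclobutane strain, cleaves heterolytically to the chlorine-stabilised silyl enol ether and the eight-membered oxocarbenium ion 16, which Et3SiH reduces irreversibly while regenerating Et3SiOTf, so the net change is H to C13 and Et3Si to the C9 oxygen. Hydride should arrive on the face of O1=C13 that is not covered by the O–Si(iPr)2–O bridge and is anti to the C12–O bond, which gives 13R (ethyl cis to C6), the same sense as the usual cis preference in silane reductions of eight-membered oxocarbenium ions. The closest known reaction types are the retro-aldol half of the de Mayo reaction, the Lewis-acid opening of donor–acceptor cyclobutanes and the Et3SiH reduction of cyclic oxocarbenium ions; the new element is their combination on a 2-oxabicyclo[4.2.0]octan-5-one so that the ring oxygen stays in the enlarged ring.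

**Step 10**
Reactants: 17 bridged triethylsilyl enol ether (7R,12R,13R)
Product: 19 bridged enol triflate (7R,12R,13R), via lithium chloroenolate 18 (not isolated)
Conditions: MeLi, THF, −20 °C; then N-(5-chloro-2-pyridyl)bis(trifluoromethanesulfonimide), −78 °C
Reagents that add atoms: N-(5-chloro-2-pyridyl)bis(trifluoromethanesulfonimide), FC(F)(F)S(=O)(=O)N(c1ccc(Cl)cn1)S(=O)(=O)C(F)(F)F
Why: Regiospecific enolate release from a silyl enol ether followed by O-sulfonylation keeps the double bond between C9 and C10 and never exposes a C8 enolate that could expel O1.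

**Step 11**
Reactants: 19 bridged enol triflate (7R,12R,13R)
Product: 20 bridged chloro-oxocene (7R,12R,13R)
Conditions: Pd(OAc)2 (5 mol %), PPh3, HCO2H, n-Bu3N, DMF, 60 °C
Reagents that add atoms: none
Why: In this palladium-catalysed formate hydrogenolysis of an enol triflate, zerovalent palladium inserts into C–OTf far faster than into the neighbouring vinylic C–Cl bond, so C9 receives hydrogen and the ring-cis chloroalkene is revealed.

**Step 12**
Reactants: 20 bridged chloro-oxocene (7R,12R,13R)
Product: 21 oxocene diol (7R,12R,13R)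
Conditions: HF·pyridine, THF, 0 °C to rt
Reagents that add atoms: none
Why: Fluoride cleavage of both Si–O bonds removes the temporary tether ring and frees the C6 and C12 hydroxyls with no change at any stereocentre.

**Step 13**
Reactants: 21 oxocene diol (7R,12R,13R)
Product: 22 C6-O-TBS oxocene alcohol (7R,12R,13R)
Conditions: TBSCl, imidazole, CH2Cl2, −10 °C
Reagents that add atoms: tert-butyldimethylsilyl chloride, CC(C)(C)[Si](C)(C)Cl
Why: Selective silylation of the primary over the hindered secondary hydroxyl isolates C12–OH for substitution.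

**Step 14**
Reactants: 22 C6-O-TBS oxocene alcohol (7R,12R,13R)
Product: 23 C6-O-TBS bromo-oxocene (7R,12S,13R)
Conditions: CBr4, P(n-C8H17)3, toluene, 70 °C
Reagents that add atoms: carbon tetrabromide, BrC(Br)(Br)Br
Why: In this Appel-type bromination, SN2 displacement of the alkoxyphosphonium ion by bromide inverts C12 from R to S and places bromine trans to the ethyl group.

**Step 15**
Reactants: 23 C6-O-TBS bromo-oxocene (7R,12S,13R)
Product: 24 bromo-oxocene C6 alcohol (7R,12S,13R)
Conditions: HF·pyridine, THF, 0 °C
Reagents that add atoms: none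
Why: Acidic fluoride desilylation frees the primary alcohol without risk of base-induced loss of HBr.

**Step 16**
Reactants: 24 bromo-oxocene C6 alcohol (7R,12S,13R)
Product: 25 bromo-oxocene C6 aldehyde (7R,12S,13R)
Conditions: Dess–Martin periodinane, CH2Cl2, 0 °C to rt
Reagents that add atoms: none
Why: Dess–Martin oxidation gives the α-alkoxy aldehyde under neutral conditions that do not epimerise C7.

**Step 17**
Reactants: 25 bromo-oxocene C6 aldehyde (7R,12S,13R); 26 allyl chloride; 27 (+)-B-methoxydiisopinocampheylborane (from (−)-α-pinene)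
Product: 30 syn-chlorohydrin (5S,6S,7R,12S,13R) bearing a C3=C4 vinyl group, via (Z)-(3-chloroallyl)diisopinocampheylborane 28 (not isolated), via diisopinocampheylborinate 29 (not isolated)
Conditions: 26, 27, LiN(c-C6H11)2, Et2O, −95 °C; BF3·OEt2; then 25, −95 °C; H2O2, pH 7 buffer, MeOH, 0 °C
Reagents that add atoms: none
Why: In this asymmetric (Z)-γ-chloroallylboration through a closed chair transition state, the Z-geometry of the borane fixes the syn C5–Cl/C6–OH relation and the isopinocampheyl groups select the aldehyde face that gives 6S, overriding the modest intrinsic bias of the α-alkoxy aldehyde.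

**Step 18**
Reactants: 30 syn-chlorohydrin (5S,6S,7R,12S,13R)
Product: 31 C6-O-triethylsilyl chlorohydrin ether
Conditions: Et3SiOTf, 2,6-lutidine, CH2Cl2, −78 °C
Reagents that add atoms: triethylsilyl trifluoromethanesulfonate, CC[Si](CC)(CC)OS(=O)(=O)C(F)(F)F
Why: Silyl triflate silylation with a non-nucleophilic base masks C6–OH without ever forming an alkoxide that could close an epoxide onto C5.

**Step 19**
Reactants: 31 C6-O-triethylsilyl chlorohydrin ether
Product: 33 C4 α-chloro aldehyde, via vicinal diol 32 (not isolated)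
Conditions: OsO4 (2 mol %), NaIO4, 2,6-lutidine, dioxane/H2O, rt
Reagents that add atoms: sodium periodate, [Na+].[O-]I(=O)(=O)=O (terminal oxygen source); osmium tetroxide, O=[Os](=O)(=O)=O (catalytic oxygen carrier)
Why: In this Lemieux–Johnson oxidation, OsO4 should dihydroxylate the monosubstituted alkene well before the trisubstituted chlorine-deactivated ring alkene, and periodate cleaves the diol under buffered conditions that spare the C5 centre.

**Step 20**
Reactants: 34 1-(triisopropylsilyl)prop-1-yne
Product: 36 1,3-bis(triisopropylsilyl)prop-1-yne, via 3-lithio-1-(triisopropylsilyl)prop-1-yne 35 (not isolated)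
Conditions: n-BuLi, THF, −20 °C; iPr3SiOTf, −78 °C to rt
Reagents that add atoms: triisopropylsilyl trifluoromethanesulfonate, CC(C)[Si](C(C)C)(C(C)C)OS(=O)(=O)C(F)(F)F
Why: Propargylic lithiation followed by C-silylation at the propargylic terminus gives the olefination reagent.

**Step 21**
Reactants: 33 C4 α-chloro aldehyde; 36 1,3-bis(triisopropylsilyl)prop-1-yne
Product: 39 C1-triisopropylsilyl C6-O-triethylsilyl derivative of the target, via 3-lithio-1,3-bis(triisopropylsilyl)prop-1-yne 37 (not isolated), via lithium beta-silylalkoxide 38 (not isolated)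
Conditions: 36, n-BuLi, THF, −20 °C; then 33, −78 to −20 °C
Reagents that add atoms: none
Why: In this Peterson olefination with a very bulky α-silyl propargyl anion, the addition should favour the adduct whose syn-elimination of silanolate gives the Z-enyne, and at low temperature this elimination should outrun epoxide closure onto C5 and avoids any palladium contact with the allylic chloride.

**Step 22**
Reactants: 39 C1-triisopropylsilyl C6-O-triethylsilyl derivative of the target
Product: 40 target
Conditions: n-Bu4NF, AcOH (1:1), THF, 0 °C to rt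
Reagents that add atoms: none
Why: Buffered fluoride desilylation removes the alkynyl and the O-silyl group together while the acetic acid keeps the C6 alkoxide protonated, so the syn-chlorohydrin does not close to an epoxide.

**Compound list**

1 | (R)-3-hydroxy-γ-butyrolactone | O=C1C[C@@H](O)CO1 | starting material
2 | (3R)-3,4-dihydroxy-N-methoxy-N-methylbutanamide | CON(C)C(=O)C[C@@H](O)CO | intermediate
3 | (3R)-4-(tert-butyldimethylsilyloxy)-3-hydroxy-N-methoxy-N-methylbutanamide | CON(C)C(=O)C[C@@H](O)CO[Si](C)(C)C(C)(C)C | intermediate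
4 | 1-butyne | CCC#C | starting material
5 | lithium but-1-yn-1-ide | [Li]C#CCC | intermediate
6 | (2R)-1-(tert-butyldimethylsilyloxy)-2-hydroxyoct-5-yn-4-one | CCC#CC(=O)C[C@@H](O)CO[Si](C)(C)C(C)(C)C | intermediate
7 | (2R)-2-[(tert-butyldimethylsilyloxy)methyl]-6-ethyl-2,3-dihydro-4H-pyran-4-one | CCC1=CC(=O)C[C@H](CO[Si](C)(C)C(C)(C)C)O1 | intermediate
8 | (2R)-2-[(tert-butyldimethylsilyloxy)methyl]-5-chloro-6-ethyl-2,3-dihydro-4H-pyran-4-one | CCC1=C(Cl)C(=O)C[C@H](CO[Si](C)(C)C(C)(C)C)O1 | intermediate
9 | (2R)-5-chloro-6-ethyl-2-(hydroxymethyl)-2,3-dihydro-4H-pyran-4-one | CCC1=C(Cl)C(=O)C[C@H](CO)O1 | intermediate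
10 | trimethyl(vinyloxy)silane | C=CO[Si](C)(C)C | starting material
11 | dichlorodiisopropylsilane | CC(C)[Si](Cl)(Cl)C(C)C | starting material
12 | lithium ethenolate | [Li]OC=C | intermediate
13 | chloro(diisopropyl)(vinyloxy)silane | C=CO[Si](Cl)(C(C)C)C(C)C | intermediate
14 | (2R)-5-chloro-2-{[diisopropyl(vinyloxy)silyl]oxymethyl}-6-ethyl-2,3-dihydro-4H-pyran-4-one | CCC1=C(Cl)C(=O)C[C@H](CO[Si](C(C)C)(C(C)C)OC=C)O1 | intermediate
15 | tricyclic photoadduct: cis-fused 6-chloro-1-ethyl-2-oxabicyclo[4.2.0]octan-5-one whose endo C8–O and C3–CH2O are joined through Si(iPr)2; 7R,10R,12R,13R in target numbering | CC[C@@]12O[C@H]3CO[Si](C(C)C)(C(C)C)O[C@@H]1C[C@]2(Cl)C(=O)C3 | intermediate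
16 | bridged oxocarbenium triflate: O1=C13 cation in the eight-membered ring, C9(OSiEt3)=C10(Cl), C6–O–Si(iPr)2–O–C12 bridge | CCC1=[O+][C@H]2CO[Si](C(C)C)(C(C)C)O[C@@H]1C/C(Cl)=C(O[Si](CC)(CC)CC)\C2.[O-]S(=O)(=O)C(F)(F)F | intermediate
17 | bridged triethylsilyl enol ether: oxocene with C9(OSiEt3)=C10(Cl) ring-cis, C13–H, C6–O–Si(iPr)2–O–C12 bridge; 7R,12R,13R | CC[C@H]1O[C@H]2CO[Si](C(C)C)(C(C)C)O[C@@H]1C/C(Cl)=C(O[Si](CC)(CC)CC)\C2 | intermediate
18 | lithium chloroenolate of the bridged oxocene | CC[C@H]1O[C@H]2CO[Si](C(C)C)(C(C)C)O[C@@H]1C/C(Cl)=C(O[Li])\C2 | intermediate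
19 | bridged enol triflate: C9(OTf)=C10(Cl); 7R,12R,13R | CC[C@H]1O[C@H]2CO[Si](C(C)C)(C(C)C)O[C@@H]1C/C(Cl)=C(OS(=O)(=O)C(F)(F)F)\C2 | intermediate
20 | bridged chloro-oxocene: C9H=C10(Cl) ring-cis, C6–O–Si(iPr)2–O–C12 bridge; 7R,12R,13R | CC[C@H]1O[C@H]2CO[Si](C(C)C)(C(C)C)O[C@@H]1C/C(Cl)=C\C2 | intermediate
21 | oxocene diol: C6–OH and C12–OH; 7R,12R,13R | OC[C@H]1C/C=C(/Cl)C[C@@H](O)[C@@H](CC)O1 | intermediate
22 | C6-O-TBS oxocene alcohol; 7R,12R,13R | CC(C)(C)[Si](C)(C)OC[C@H]1C/C=C(/Cl)C[C@@H](O)[C@@H](CC)O1 | intermediate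
23 | C6-O-TBS bromo-oxocene; 7R,12S,13R | CC(C)(C)[Si](C)(C)OC[C@H]1C/C=C(/Cl)C[C@H](Br)[C@@H](CC)O1 | intermediate
24 | bromo-oxocene C6 alcohol; 7R,12S,13R | OC[C@H]1C/C=C(/Cl)C[C@H](Br)[C@@H](CC)O1 | intermediate
25 | bromo-oxocene C6 aldehyde; 7R,12S,13R | O=C[C@H]1C/C=C(/Cl)C[C@H](Br)[C@@H](CC)O1 | intermediate
26 | allyl chloride | C=CCCl | starting material
27 | (+)-B-methoxydiisopinocampheylborane | COB([C@H]1C[C@H]2C[C@@H]([C@@H]1C)C2(C)C)[C@H]1C[C@H]2C[C@@H]([C@@H]1C)C2(C)C | starting material
28 | (Z)-(3-chloroallyl)diisopinocampheylborane | Cl/C=C\CB([C@H]1C[C@H]2C[C@@H]([C@@H]1C)C2(C)C)[C@H]1C[C@H]2C[C@@H]([C@@H]1C)C2(C)C | intermediate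
29 | diisopinocampheylborinate of chlorohydrin 30 | C=C[C@H](Cl)[C@@H](OB([C@H]2C[C@H]3C[C@@H]([C@@H]2C)C3(C)C)[C@H]2C[C@H]3C[C@@H]([C@@H]2C)C3(C)C)[C@H]1C/C=C(/Cl)C[C@H](Br)[C@@H](CC)O1 | intermediate
30 | syn-chlorohydrin with terminal vinyl group; 5S,6S,7R,12S,13R | C=C[C@H](Cl)[C@@H](O)[C@H]1C/C=C(/Cl)C[C@H](Br)[C@@H](CC)O1 | intermediate
31 | C6-O-triethylsilyl ether of 30 | C=C[C@H](Cl)[C@@H](O[Si](CC)(CC)CC)[C@H]1C/C=C(/Cl)C[C@H](Br)[C@@H](CC)O1 | intermediate
32 | C3,C4 vicinal diol (C4 epimers) | OCC(O)[C@H](Cl)[C@@H](O[Si](CC)(CC)CC)[C@H]1C/C=C(/Cl)C[C@H](Br)[C@@H](CC)O1 | intermediate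
33 | C4 α-chloro aldehyde: (2R,3S)-2-chloro-3-(triethylsilyloxy)-3-(oxocenyl)propanal | O=C[C@H](Cl)[C@@H](O[Si](CC)(CC)CC)[C@H]1C/C=C(/Cl)C[C@H](Br)[C@@H](CC)O1 | intermediate
34 | 1-(triisopropylsilyl)prop-1-yne | CC#C[Si](C(C)C)(C(C)C)C(C)C | starting material
35 | 3-lithio-1-(triisopropylsilyl)prop-1-yne | [Li]CC#C[Si](C(C)C)(C(C)C)C(C)C | intermediate
36 | 1,3-bis(triisopropylsilyl)prop-1-yne | CC(C)[Si](C(C)C)(C(C)C)CC#C[Si](C(C)C)(C(C)C)C(C)C | intermediate
37 | 3-lithio-1,3-bis(triisopropylsilyl)prop-1-yne | [Li]C(C#C[Si](C(C)C)(C(C)C)C(C)C)[Si](C(C)C)(C(C)C)C(C)C | intermediate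
38 | lithium β-silylalkoxide adduct (C3 and C4 not defined) | [Li]OC(C(C#C[Si](C(C)C)(C(C)C)C(C)C)[Si](C(C)C)(C(C)C)C(C)C)[C@H](Cl)[C@@H](O[Si](CC)(CC)CC)[C@H]1C/C=C(/Cl)C[C@H](Br)[C@@H](CC)O1 | intermediate
39 | C1-triisopropylsilyl C6-O-triethylsilyl derivative of the target | CC(C)[Si](C(C)C)(C(C)C)C#C/C=C\[C@H](Cl)[C@@H](O[Si](CC)(CC)CC)[C@H]1C/C=C(/Cl)C[C@H](Br)[C@@H](CC)O1 | intermediate
40 | target; 3Z,5S,6S,7R,12S,13R | C#C/C=C\[C@H](Cl)[C@@H](O)[C@H]1C/C=C(/Cl)C[C@H](Br)[C@@H](CC)O1 | target

**Step count**

Total step count: 22. Longest linear sequence: 21 (steps 1 to 19, 21 and 22; step 20 is a side branch).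

**Steps most likely to fail**

1. **Step 9.**
   - What may go wrong: ionic hydrogenation of the activated C9 carbonyl before the C10–C13 bond breaks, proton loss from the oxocarbenium ion, erosion of the silaketal by the silyl triflate, or poor facial selectivity of hydride delivery at C13.
   - Fallback (known chemistry, radical instead of ionic cleavage): it sets out from 15. Luche reduction (NaBH4, CeCl3·7H2O, MeOH) gives the tricyclic C9 carbinol F1, and either epimer serves. 1,1'-Thiocarbonyldiimidazole with DMAP converts it into the imidazolylthiocarbonate F2. Bu3SnH/AIBN in hot toluene then starts a Barton–McCombie reaction. The C9 cyclobutylcarbinyl radical undergoes β-scission of C10–C13 toward the tertiary α-alkoxy radical at C13, which takes hydrogen from the stannane on the face away from the tether.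
   - Return point: 20, so steps 10 and 11 are also bypassed.

2. **Step 8.**
   - What may go wrong: slow closure of the flexible eight-membered temporary ring, so that the triplet decays or dimerises; hydrolytic loss of the silyl enol ether; or secondary photolysis of the α-chloro ketone.
   - Fallback (a shorter, carbon-bound tether): it sets out from 9. Chloro(dimethyl)vinylsilane and imidazole give the vinylsilyl ether F3. Irradiation of F3 closes a seven-membered temporary ring and gives the sila-tricyclic photoadduct F4 with an endo C12–Si bond. A β-silyl oxocarbenium ion would lose silicon, so the ring is enlarged by the radical route: Luche reduction to the carbinol F5, acylation to the imidazolylthiocarbonate F6, and Bu3SnH/AIBN to the oxasila-bridged chloro-oxocene F7. Tamao–Fleming oxidation (H2O2, KF, KHCO3, THF/MeOH) then replaces C12–Si by C12–OH with retention and frees C6–OH.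
   - Return point: 21.

3. **Step 21.**
   - What may go wrong: enolisation and epimerisation at C5 by the lithium reagent, displacement of chloride by the C4 alkoxide before the silanolate leaves, or erosion of Z-selectivity with the branched aldehyde.
   - Fallback (Wittig plus cross-coupling instead of Peterson): it sets out from 33. Stork–Zhao olefination (iodomethyltriphenylphosphonium iodide, NaHMDS, THF/DMPU, −78 °C) gives the Z-vinyl iodide F8. A short Sonogashira coupling at low temperature with (triisopropylsilyl)acetylene (Pd(PPh3)4, CuI, iPr2NH) relies on the much faster oxidative addition of the vinyl iodide than of the hindered allylic chloride.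
   - Return point: 39.

**Further compounds**

F1 | step 9 | tricyclic C9 carbinol of 15 (either C9 epimer) | CC[C@@]12O[C@H]3CO[Si](C(C)C)(C(C)C)O[C@@H]1C[C@]2(Cl)C(O)C3
F2 | step 9 | C9 O-(imidazol-1-ylthiocarbonyl) derivative of F1 | CC[C@@]12O[C@H]3CO[Si](C(C)C)(C(C)C)O[C@@H]1C[C@]2(Cl)C(OC(=S)n1ccnc1)C3
F3 | step 8 | (2R)-5-chloro-2-{[dimethyl(vinyl)silyl]oxymethyl}-6-ethyl-2,3-dihydro-4H-pyran-4-one | CCC1=C(Cl)C(=O)C[C@H](CO[Si](C)(C)C=C)O1
F4 | step 8 | sila-tricyclic photoadduct with endo C12–Si bond | CC[C@@]12O[C@H]3CO[Si](C)(C)[C@@H]1C[C@]2(Cl)C(=O)C3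
F5 | step 8 | C9 carbinol of F4 (either C9 epimer) | CC[C@@]12O[C@H]3CO[Si](C)(C)[C@@H]1C[C@]2(Cl)C(O)C3
F6 | step 8 | C9 O-(imidazol-1-ylthiocarbonyl) derivative of F5 | CC[C@@]12O[C@H]3CO[Si](C)(C)[C@@H]1C[C@]2(Cl)C(OC(=S)n1ccnc1)C3
F7 | step 8 | oxasila-bridged chloro-oxocene (C6–O–SiMe2–C12 bridge) | CC[C@H]1O[C@H]2CO[Si](C)(C)[C@@H]1C/C(Cl)=C\C2
F8 | step 21 | Z-vinyl iodide from aldehyde 33 | I/C=C\[C@H](Cl)[C@@H](O[Si](CC)(CC)CC)[C@H]1C/C=C(/Cl)C[C@H](Br)[C@@H](CC)O1
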